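**Remarks on the chemistry**

- Atom labels: ring B is the central ring, with OH on C1, the outer rings on C2 and C6 and allyl on C4. Rings A and C are the outer rings, each joined through C1', with OH on C2' and allyl on C5'. Compounds 6, 8 and 12 carry the same pattern throughout: oxygen on C1 and both C2', bromine or allyl on C4 and both C5'.
- After the key step the phenols are masked as acetates and not as methyl ethers. Ester methanolysis cannot touch terminal alkenes, whereas ether cleavage with a boron halide can add HBr to them.
- In the threefold steps 4 to 6 the partly converted species are mixtures of positional isomers, not single compounds, and are not numbered.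

## Structural features

Dunnianol is a meta-terphenyl: central ring B carries OH on C1, outer rings A and C on C2 and C6, and an allyl group on C4, and each outer ring is joined through C1' with OH on C2' and allyl on C5'. There is no stereocentre, and with free rotation about the two biaryl bonds a mirror plane through C1 and C4 makes rings A and C equivalent, which invites two-directional synthesis. The fragile groups are the three allyl groups, terminal alkenes that migrate into conjugation with base or with hydride-bearing palladium species, add HBr and are oxidised by divalent palladium, and the three electron-rich phenols, two of which form 2,2'-biphenol units that oxidise easily to quinones. The difficulty is regiochemical and not skeletal: each outer ring needs oxygen exactly ortho to the biaryl bond and allyl exactly para to that oxygen, and three allyl groups must arrive late and survive the unmasking of three phenols. The key step exploits the position of O1 on ring B, which lies four bonds from C2' of ring A and of ring C (O1–C1–C2–C1'–C2' and O1–C1–C6–C1'–C2'), so palladium held on O1 reaches either C2'–H bond through a six-membered palladacycle. Bromine atoms on C4 and on both C5' stand in for the allyl groups during that oxidation, block the position para to every oxygen and mark the sites of the later C–C couplings.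

## Logic of the disconnections

12 to 11. The three phenolic O–H bonds of 12 are traced back to three O–acyl bonds in 11. The cut is placed there so that the last operation cannot reach a terminal alkene. Nothing is gained in skeleton, but the end game becomes a simple ester exchange. The forward step must cleave three aryl esters with base mild enough to leave the double bonds in place, and must exclude air from the phenoxides.

11 to 9 and 10. The bonds cut are C4–CH2 on ring B and the two C5'–CH2 bonds on rings A and C. The three allyl groups are alike and sit on sp2 carbons, so one palladium-catalysed operation with 10 can deliver all of them, and their removal takes the oxidation-sensitive alkenes out of everything upstream. The forward step must reach full conversion at three C–Br bonds without double-bond migration. The ester groups of 9 help by lowering the electron density para to each bromine and are inert to a neutral coupling.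

9 to 8. Three O–acyl bonds are cut. This only unmasks the phenols, but it makes 8 the direct product of the key step. The forward step must acylate all three oxygens, including the crowded O1.

8 to 6, through 7. The two C2'–O bonds are cut. This is the strategic simplification: two of the three oxygens disappear, the outer rings become plain 3-bromophenyl groups, and the precursor carries a single hydroxyl that also serves as the directing group. The forward step must choose C2' over C6' on each ring, must hydroxylate and not close a furan ring, must turn over twice from one directing oxygen, and must leave three C–Br bonds and the phenols intact under an oxidant.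

6 to 3 and 4, through 5. The two biaryl bonds C2–C1' and C6–C1' are cut. The symmetry of 6 lets both be made in one operation from three monocyclic pieces, and 4 is commercial. The forward step must couple at the two C–I bonds of 3 beside a free phenoxide while every C–Br bond (in 3, in 4 and in 6) stays untouched.

3 to 1, through 2. The two C–I bonds ortho to the hydroxyl are cut, which leads to 1, a commercial compound whose para position is already blocked by bromine. The forward step only needs two equivalents of an iodonium source and clean ortho substitution.

## Other disconnections considered

Alternative 1: The cut runs through ring B itself, at C2–C3 and C5–C6. C1 with its oxygen, C2 and C6 would come from the symmetrical ketone 1,3-bis(5-allyl-2-methoxyphenyl)propan-2-one A1, and C3, C4 and C5 with the C4 allyl group from the 2-allyl-substituted vinamidinium hexafluorophosphate A2. In the forward direction a base would form the enolate of A1, each benzylic carbon would add to one iminium terminus of A2 with loss of a dimethylamino group, and the second addition would close ring B, which aromatises to 4-allyl-2,6-bis(5-allyl-2-methoxyphenyl)phenol A3.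
- In favour: the plan is convergent, O1 and the C4 substituent are fixed by construction, the outer oxygens are present from the start so no choice between two ortho positions arises, and neither a transition metal nor tin is needed.
- Against: the condensation needs strong base and heat with three allyl groups present, so migration of the double bonds into conjugation is a real hazard. A2 is not a stock reagent, and its formylation-type preparation beside a terminal alkene is uncertain. A1 is a multi-step target in its own right. A3 still has two aryl methyl ethers to cleave next to three terminal alkenes, which is the end-game problem the chosen plan avoids.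
- Comparison: on structure this plan is the better one for regiochemical certainty, because the chosen plan relies on steric discrimination between C2' and C6'. On mechanism it is a polar condensation with no oxidant near the phenols, which is at least equal for the phenols but worse for the allyl groups. On step economy it is equal or better in convergence, but the total count (A1, A2, condensation to A3, ether cleavage) is expected to exceed six steps.

Alternative 2: The cut goes through each outer ring at C1'–C2' and C3'–C4', so rings A and C are built last. The substrate would be the bis-pyrone 3,3'-(5-allyl-2-methoxy-1,3-phenylene)bis(5-bromo-2H-pyran-2-one) A4 and the two-carbon partner 1,1-dimethoxyethene A5. Each pyrone ring of A4 would act as the diene across its C3 and C6 in an inverse-demand Diels–Alder reaction. The nucleophilic CH2 terminus of A5 should bond to pyrone C6 and the acetal carbon to pyrone C3. Cycloreversion of the bridged lactone with loss of the carboxyl bridge, followed by loss of one methoxy group, would then give 4-allyl-2,6-bis(5-bromo-2-methoxyphenyl)anisole A6.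
- In favour: the C2' oxygen and the C5' bromine are placed by orbital polarity with no competing ortho site, no oxidant is used, and the ring-B allyl group can be present early because the conditions are thermal.
- Against: A4 needs two C3-selective couplings of a dihalopyrone to a doubly metalated ring-B piece. A5 is moisture-sensitive and polymerises easily. The 3-aryl-5-bromopyrone units of A4 are only moderately electron-poor and would probably need forcing temperatures. After A6 there remain a double allylation and the cleavage of three methyl ethers next to three alkenes.
- Comparison: on structure this plan is the better one for certainty of the outer-ring pattern. On mechanism it is pericyclic and needs no directing group, which is equal or better for tolerance of the phenol oxidation level. On step economy it is clearly longer than the chosen plan and ends with the less safe deprotection.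

Alternative 3: The cut is at the two C5'–CH2 bonds, with the outer rings raised to the quinone monoketal level in 3,3'-(5-allyl-2-methoxy-1,3-phenylene)bis(4,4-dimethoxycyclohexa-2,5-dien-1-one) A7. In the forward direction the Grignard reagent allylmagnesium bromide A8 would add 1,2 to each C5' carbonyl of A7. A reductive work-up with zinc in a carboxylic acid would then remove the tertiary carbinol oxygen and the ketal, re-aromatising both rings to give 4-allyl-2,6-bis(5-allyl-2-hydroxyphenyl)anisole A9.
- In favour: the polarity inversion makes the carbon para to the phenol oxygen electrophilic, so two C–C bonds are made with A8, a cheap reagent, and without palladium, tin or halide. The allyl group lands para to oxygen by construction, and the outer phenols emerge free.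
- Against: A7 must first be made by twofold oxidative dearomatisation of a more highly oxygenated terphenyl, which adds steps and an extra oxygen that is later thrown away. An allyl metal reagent such as A8 can partition between 1,2- and conjugate addition. The doubly allylic carbinol formed can undergo dienone–phenol rearrangement with allyl migration under the acidic reduction, which would misplace the allyl group. A9 still has the ring-B methyl ether to cleave beside three alkenes.
- Comparison: on structure it is the equal of the chosen plan in the final pattern and better in that two allyl groups need no cross-coupling. On mechanism it avoids the choice between two ortho C–H bonds, a point in its favour, but it depends on the behaviour of allyl groups in cationic dienone intermediates. On step economy it is expected to be longer than six steps.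

Key step: step 3

## Route

Step 1
Reactants: 1 4-bromophenol
Product: 3 4-bromo-2,6-diiodophenol, via 4-bromo-2-iodophenol 2 (not isolated)
Conditions: NIS (2.2 equiv), p-TsOH·H2O (10 mol %), MeCN, 0 °C to rt
Reagents that add atoms: N-iodosuccinimide, O=C1CCC(=O)N1I
Why: Electrophilic aromatic iodination; the hydroxyl directs to its two ortho positions, the para position is blocked by bromine, and acid-activated NIS is a mild iodonium source, so two equivalents should stop at the 2,6-diiodide.

Step 2
Reactants: 3 4-bromo-2,6-diiodophenol; 4 3-bromophenylboronic acid
Product: 6 4-bromo-2,6-bis(3-bromophenyl)phenol, via monoarylated iodophenol 5 (not isolated)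
Conditions: 4 (2.3 equiv), Pd(PPh3)4 (5 mol %), 2 M aq. Na2CO3, DME, 70 °C, argon
Reagents that add atoms: 3-bromophenylboronic acid (4), OB(O)c1cccc(Br)c1
Why: Twofold Suzuki–Miyaura coupling; zerovalent palladium carrying PPh3 inserts into C–I bonds far faster than into C–Br bonds, so at moderate temperature both iodides should couple while the bromines of 3, 4 and 6 stay intact. The phenol is tolerated as its phenoxide in aqueous carbonate and is needed free for step 3.

Step 3
Reactants: 6 4-bromo-2,6-bis(3-bromophenyl)phenol
Product: 8 4-bromo-2,6-bis(5-bromo-2-hydroxyphenyl)phenol, via monohydroxylated terphenyl 7 (not isolated)
Conditions: Pd(OAc)2 (10 mol %), t-BuOOH (5.5 M in decane, 5 equiv, in portions), DCE, 80 °C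
Reagents that add atoms: tert-butyl hydroperoxide, CC(C)(C)OO
Why: The phenoxide oxygen O1 of 6 binds Pd(OAc)2, and acetate-assisted concerted metalation–deprotonation of the C2'–H bond of one outer ring gives a six-membered oxapalladacycle (Pd, O1, C1, C2, C1', C2'). tert-Butyl hydroperoxide should oxidise this divalent palladium aryl to a tetravalent palladium aryl hydroxide, C2'–O reductive elimination then releases the new phenol and divalent palladium, and the same O1 steers the catalyst to the second outer ring, so that 7 reacts on to 8 in the same flask. The closest known reaction type is the hydroxyl-directed, Pd(OAc)2-catalysed ortho C–H hydroxylation of 2-arylphenols to 2,2'-biphenols with a hydroperoxide; here one directing oxygen serves two aryl groups in turn. No ring is closed and no stereocentre is formed, so neither a mode of closure nor a stereocontrol element is involved. Site selectivity between the two ortho positions of each outer ring is needed: C6' lies between the biaryl bond and the C5' bromine and is closed to the bulky acetate-bound palladium, whereas C2' is unhindered and para to bromine. Chemoselectivity for hydroxylation over C–O ring closure to a dibenzofuran is needed: the peroxide takes the palladacycle to the tetravalent state, where transfer of OH to C2' is expected to outrun reductive elimination onto the crowded, doubly ortho-arylated O1. The bromine on C4 shields C3 and C5 of ring B from hydroxylation directed by the new outer hydroxyls, and bromine para to every oxygen closes the route to para-quinones. The C–Br bonds should be inert because the cycle runs between divalent and tetravalent palladium and never passes through zerovalent palladium.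

Step 4
Reactants: 8 4-bromo-2,6-bis(5-bromo-2-hydroxyphenyl)phenol
Product: 9 4-bromo-2,6-bis(2-acetoxy-5-bromophenyl)phenyl acetate (triacetate of 8)
Conditions: Ac2O (6 equiv), pyridine, DMAP (10 mol %), CH2Cl2, rt
Reagents that add atoms: acetic anhydride, CC(=O)OC(C)=O
Why: DMAP-catalysed O-acylation of all three phenols, including the hindered O1 between two aryl groups. The acetates remove the acidic protons, make each C–Br bond less electron-rich for oxidative addition in step 5, and can later be removed without acid, Lewis acid or heat.

Step 5
Reactants: 9 4-bromo-2,6-bis(2-acetoxy-5-bromophenyl)phenyl acetate; 10 allyltributylstannane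
Product: 11 4-allyl-2,6-bis(2-acetoxy-5-allylphenyl)phenyl acetate (tri-O-acetyldunnianol)
Conditions: 10 (4.5 equiv), Pd(PPh3)4 (10 mol %), toluene (degassed), 105 °C, argon
Reagents that add atoms: allyltributylstannane (10), C=CC[Sn](CCCC)(CCCC)CCCC
Why: Threefold Stille allylation; oxidative addition of zerovalent palladium into each C–Br bond, allyl transfer from tin and reductive elimination form the C4–CH2 bond and both C5'–CH2 bonds. The medium is neutral, so the aryl acetates survive, and stopping at full conversion limits alkene isomerisation through hydride addition and elimination at palladium.

Step 6
Reactants: 11 4-allyl-2,6-bis(2-acetoxy-5-allylphenyl)phenyl acetate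
Product: 12 dunnianol, 4-allyl-2,6-bis(5-allyl-2-hydroxyphenyl)phenol
Conditions: K2CO3 (0.3 equiv), MeOH/THF (degassed), rt, argon; then aq. NH4Cl
Reagents that add atoms: none
Why: Base-catalysed transesterification; aryl acetates are activated esters and exchange with methanol at room temperature, which is too mild to move the terminal alkenes into conjugation, and exclusion of air protects the phenoxides.

## Compound list

1 | 4-bromophenol | Oc1ccc(Br)cc1 | starting material
2 | 4-bromo-2-iodophenol | Oc1ccc(Br)cc1I | intermediate
3 | 4-bromo-2,6-diiodophenol | Oc1c(I)cc(Br)cc1I | intermediate
4 | 3-bromophenylboronic acid | OB(O)c1cccc(Br)c1 | starting material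
5 | 4-bromo-2-(3-bromophenyl)-6-iodophenol | Oc1c(I)cc(Br)cc1-c1cccc(Br)c1 | intermediate
6 | 4-bromo-2,6-bis(3-bromophenyl)phenol | Oc1c(-c2cccc(Br)c2)cc(Br)cc1-c1cccc(Br)c1 | intermediate
7 | 4-bromo-2-(3-bromophenyl)-6-(5-bromo-2-hydroxyphenyl)phenol | Oc1ccc(Br)cc1-c1cc(Br)cc(-c2cccc(Br)c2)c1O | intermediate
8 | 4-bromo-2,6-bis(5-bromo-2-hydroxyphenyl)phenol | Oc1ccc(Br)cc1-c1cc(Br)cc(-c2cc(Br)ccc2O)c1O | intermediate
9 | 4-bromo-2,6-bis(2-acetoxy-5-bromophenyl)phenyl acetate | CC(=O)Oc1ccc(Br)cc1-c1cc(Br)cc(-c2cc(Br)ccc2OC(C)=O)c1OC(C)=O | intermediate
10 | allyltributylstannane | C=CC[Sn](CCCC)(CCCC)CCCC | starting material
11 | 4-allyl-2,6-bis(2-acetoxy-5-allylphenyl)phenyl acetate | C=CCc1ccc(OC(C)=O)c(-c2cc(CC=C)cc(-c3cc(CC=C)ccc3OC(C)=O)c2OC(C)=O)c1 | intermediate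
12 | dunnianol | C=CCc1ccc(O)c(-c2cc(CC=C)cc(-c3cc(CC=C)ccc3O)c2O)c1 | target

Total step count: 6. Longest linear sequence: 6 steps (1 to 3 to 6 to 8 to 9 to 11 to 12).

## Steps least certain to work

Step 3 (key step).
- What may go wrong: C–O reductive elimination onto O1 may compete with hydroxylation and close a furan ring, especially if the peroxide is consumed faster than the palladacycle is oxidised. The phenoxides may also suffer one-electron oxidation by alkoxyl or peroxyl radicals from the hydroperoxide, which would drain material into quinoid products. The reaction may stall after the first hydroxylation, because the 2,2'-biphenolate formed can chelate divalent palladium and slow the second turnover.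
- Fallback: set out from 3 and bring the outer oxygens in with the coupling partner instead of by C–H oxidation. Suzuki–Miyaura coupling of 3 with 5-bromo-2-methoxyphenylboronic acid (COc1ccc(Br)cc1B(O)O; Pd(PPh3)4, aq. Na2CO3, DME, 70 °C) should give 4-bromo-2,6-bis(5-bromo-2-methoxyphenyl)phenol F1. Cleavage of the two methyl ethers with BBr3 in CH2Cl2 is harmless at this stage because no alkene is present yet, and it returns the route at 8. The step count stays at six.

Step 2.
- What may go wrong: halide discrimination may erode. The iodides of 3 sit on an electron-rich phenoxide, and the second one is flanked by the new aryl group, so oxidative addition at C–I is slowed. Insertion of zerovalent palladium into C–Br bonds of 4, 5 or 6 could then compete and lead to oligoarylation, or the reaction could stop at the mono-coupled stage.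
- Fallback: set out from 3 and take the phenoxide out of the coupling. O-Methylation (MeI, K2CO3, DMF) gives 4-bromo-2,6-diiodoanisole F2, whose C–I bonds on a neutral ring restore a wide rate gap over C–Br. Coupling with 4 (Pd(PPh3)4, aq. Na2CO3, toluene/EtOH, 70 °C) gives 4-bromo-2,6-bis(3-bromophenyl)anisole F3. BBr3 in CH2Cl2 then frees the phenol and returns the route at 6, at the cost of two extra steps.

Step 5.
- What may go wrong: the threefold coupling may not go to completion if the catalyst decays, leaving partly allylated material. Prolonged heating may cause migration of the terminal double bonds into conjugation with the rings through hydride addition and elimination at palladium, giving propenyl isomers that are hard to separate.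
- Fallback: set out from 8 and change both the mask and the allyl donor. MOMCl and i-Pr2NEt in CH2Cl2 give 5-bromo-1,3-bis[5-bromo-2-(methoxymethoxy)phenyl]-2-(methoxymethoxy)benzene F4. These base-stable acetals allow a fluoride-activated Suzuki–Miyaura allylation with allylboronic acid pinacol ester (C=CCB1OC(C)(C)C(C)(C)O1; Pd(PPh3)4, CsF, THF, 65 °C), at lower temperature than the tin coupling, to give tri-O-(methoxymethyl)dunnianol F5. Dilute HCl in MeOH at 40 °C removes the acetals without affecting the allyl groups and returns the route at 12. The step count is unchanged.

## Further compounds

F1 | step 3 | 4-bromo-2,6-bis(5-bromo-2-methoxyphenyl)phenol | COc1ccc(Br)cc1-c1cc(Br)cc(-c2cc(Br)ccc2OC)c1O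
F2 | step 2 | 4-bromo-2,6-diiodoanisole | COc1c(I)cc(Br)cc1I
F3 | step 2 | 4-bromo-2,6-bis(3-bromophenyl)anisole | COc1c(-c2cccc(Br)c2)cc(Br)cc1-c1cccc(Br)c1
F4 | step 5 | 5-bromo-1,3-bis[5-bromo-2-(methoxymethoxy)phenyl]-2-(methoxymethoxy)benzene | COCOc1ccc(Br)cc1-c1cc(Br)cc(-c2cc(Br)ccc2OCOC)c1OCOC
F5 | step 5 | 5-allyl-1,3-bis[5-allyl-2-(methoxymethoxy)phenyl]-2-(methoxymethoxy)benzene (tri-O-(methoxymethyl)dunnianol) | C=CCc1ccc(OCOC)c(-c2cc(CC=C)cc(-c3cc(CC=C)ccc3OCOC)c2OCOC)c1
A1 | alternative 1 | 1,3-bis(5-allyl-2-methoxyphenyl)propan-2-one | C=CCc1ccc(OC)c(CC(=O)Cc2cc(CC=C)ccc2OC)c1
A2 | alternative 1 | N-[2-allyl-3-(dimethylamino)prop-2-en-1-ylidene]-N-methylmethanaminium hexafluorophosphate | C=CCC(C=[N+](C)C)=CN(C)C.F[P-](F)(F)(F)(F)F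
A3 | alternative 1 | 4-allyl-2,6-bis(5-allyl-2-methoxyphenyl)phenol | C=CCc1cc(-c2cc(CC=C)ccc2OC)c(O)c(-c2cc(CC=C)ccc2OC)c1
A4 | alternative 2 | 3,3'-(5-allyl-2-methoxy-1,3-phenylene)bis(5-bromo-2H-pyran-2-one) | C=CCc1cc(-c2cc(Br)coc2=O)c(OC)c(-c2cc(Br)coc2=O)c1
A5 | alternative 2 | 1,1-dimethoxyethene | C=C(OC)OC
A6 | alternative 2 | 4-allyl-2,6-bis(5-bromo-2-methoxyphenyl)anisole | C=CCc1cc(-c2cc(Br)ccc2OC)c(OC)c(-c2cc(Br)ccc2OC)c1
A7 | alternative 3 | 3,3'-(5-allyl-2-methoxy-1,3-phenylene)bis(4,4-dimethoxycyclohexa-2,5-dien-1-one) | C=CCc1cc(C2=CC(=O)C=CC2(OC)OC)c(OC)c(C2=CC(=O)C=CC2(OC)OC)c1
A8 | alternative 3 | allylmagnesium bromide | C=CC[Mg]Br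
A9 | alternative 3 | 4-allyl-2,6-bis(5-allyl-2-hydroxyphenyl)anisole | C=CCc1ccc(O)c(-c2cc(CC=C)cc(-c3cc(CC=C)ccc3O)c2OC)c1
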